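The terminal (+)-catechin unit is built de novo and its pyran ring is closed by forming the O1–C8a aryl ether bond: the C2 alkoxide of an acyclic 1,3-diarylpropan-1-ol displaces fluoride from the A-ring (intramolecular SNAr). The step exploits the phloroglucinol pattern of the terminal A-ring: a fluorine at C8a lies meta to the C5 and C7 oxygens, and it had earlier directed ortho-metalation to attach C4. Because the C2–O bond is never broken, the anti C2/C3 diad (C3 bought as methyl (S)-glycidate, C2 relayed by Felkin addition) becomes the 2,3-trans ring. Two C4→C8 couplings with an epicatechin gallate electrophile and hydrogenolysis finish the trimer.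

Key step: step 6

Remark: the target is read as (−)-epicatechin 3-O-gallate-(4β→8)-(−)-epicatechin 3-O-gallate-(4β→8)-(+)-catechin (units 2R,3R / 2R,3R / 2R,3S; both interflavan bonds 3,4-trans). Short-lived cations and the Meisenheimer adduct are treated as mechanistic intermediates and are not numbered.

Step 1
Reactants: 1 1,3,5-trifluorobenzene
Product: 2 1,3-bis(benzyloxy)-5-fluorobenzene
Conditions: BnOH (2.05 equiv), NaH (2.1 equiv), NMP, 0 → 70 °C
Reagents that add atoms: benzyl alcohol, OCc1ccccc1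
Why: Two successive nucleophilic aromatic substitutions by benzyloxide, each fluorine being activated inductively by the meta fluorines; the third displacement is the slowest once two alkoxy groups are in place, so the stoichiometry should stop the reaction at the bis-ether.

Step 2
Reactants: 2 1,3-bis(benzyloxy)-5-fluorobenzene; 3 methyl (S)-glycidate
Product: 6 methyl (2S)-3-[2,4-bis(benzyloxy)-6-fluorophenyl]-2-hydroxypropanoate, via aryllithium 4 (not isolated), via arylmagnesium bromide 5 (not isolated)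
Conditions: n-BuLi, THF, −78 °C; MgBr2·OEt2, −78 °C; then 3, CuI (10 mol%), −78 → −30 °C; aq NH4Cl
Reagents that add atoms: none
Why: Directed ortho-metalation should occur at the C–H flanked by F and OBn (the most acidic site), Li→Mg exchange suppresses loss of LiF, and the copper-catalysed Grignard opening of the epoxide at its CH2 carbon (SN2) leaves the purchased (S) centre untouched.

Step 3
Reactants: 6 methyl (2S)-3-[2,4-bis(benzyloxy)-6-fluorophenyl]-2-hydroxypropanoate
Product: 7 methyl (2S)-2-(benzyloxy)-3-[2,4-bis(benzyloxy)-6-fluorophenyl]propanoate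
Conditions: BnBr, Ag2O, CH2Cl2, rt, dark
Reagents that add atoms: benzyl bromide, BrCc1ccccc1
Why: Silver(I) oxide-mediated O-benzylation (Williamson-type etherification under non-basic conditions) alkylates the α-hydroxy ester without enolisation, so the stereocentre is kept.

Step 4
Reactants: 7 methyl (2S)-2-(benzyloxy)-3-[2,4-bis(benzyloxy)-6-fluorophenyl]propanoate
Product: 8 (2S)-2-(benzyloxy)-3-[2,4-bis(benzyloxy)-6-fluorophenyl]propanal
Conditions: DIBAL-H (1.1 equiv), CH2Cl2, −78 °C; Rochelle salt; used crude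
Reagents that add atoms: none
Why: Partial DIBAL-H reduction of an α-alkoxy ester stops at the chelated hemiacetal aluminate at −78 °C and releases the aldehyde on work-up; immediate use should avoid epimerisation.

Step 5
Reactants: 8 (2S)-2-(benzyloxy)-3-[2,4-bis(benzyloxy)-6-fluorophenyl]propanal; 9 4-bromo-1,2-bis(benzyloxy)benzene
Product: 12 (1R,2S)-2-(benzyloxy)-1-[3,4-bis(benzyloxy)phenyl]-3-[2,4-bis(benzyloxy)-6-fluorophenyl]propan-1-ol, via aryllithium 10 (not isolated), via aryltitanium triisopropoxide 11 (not isolated)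
Conditions: 9, n-BuLi, THF, −78 °C; ClTi(OiPr)3, −78 → −40 °C; then 8, −78 → −20 °C; aq NH4Cl
Reagents that add atoms: none
Why: The weakly Lewis acidic aryltitanium triisopropoxide cannot chelate the α-benzyloxy aldehyde, so the addition should follow the polar Felkin–Anh model (attack anti to the C–OBn bond) and set the carbinol centre 1,2-anti to the existing one (non-chelation-controlled organotitanium addition).

Step 6
Reactants: 12 (1R,2S)-2-(benzyloxy)-1-[3,4-bis(benzyloxy)phenyl]-3-[2,4-bis(benzyloxy)-6-fluorophenyl]propan-1-ol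
Product: 14 3,5,7,3',4'-penta-O-benzyl-(+)-catechin, via potassium alkoxide 13 (not isolated)
Conditions: KHMDS (1.2 equiv), 18-crown-6, THF/DMPU, 0 → 60 °C
Reagents that add atoms: none
Why: KHMDS converts 12 into the potassium alkoxide 13, whose oxygen adds to the fluorine-bearing A-ring carbon to give a Meisenheimer adduct that expels fluoride (addition–elimination SNAr). The closest known reaction type is the intramolecular etherification of fluoroarenes by alkoxides used to close chroman and flavan rings. The pyran ring closes in a 6-exo-trig mode at the arene carbon and forms the O1–C8a bond. No stereocentre is created: the C2–O bond is carried through unbroken, so the anti C1/C2 diad of 12 necessarily becomes the 2,3-trans (2R,3S) ring with both substituents equatorial. The step needs selectivity for six- over five-membered closure and for the right carbon: the C3 oxygen is benzylated so only the benzylic oxygen can attack, there is a single C–F bond, and the C5 and C7 benzyloxy groups are meta to it, where they activate inductively and cannot donate into the ipso carbon.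

Step 7
Reactants: 15 (−)-epicatechin
Product: 16 5,7,3',4'-tetra-O-benzyl-(−)-epicatechin
Conditions: BnBr (4.4 equiv), K2CO3, DMF, 0 °C → rt
Reagents that add atoms: benzyl bromide, BrCc1ccccc1
Why: Williamson etherification with carbonate deprotonates only the four phenols, so the secondary C3 hydroxyl should stay free and both stereocentres are untouched.

Step 8
Reactants: 16 5,7,3',4'-tetra-O-benzyl-(−)-epicatechin
Product: 17 5,7,3',4'-tetra-O-benzyl-4β-(2-ethoxyethoxy)-(−)-epicatechin
Conditions: DDQ (2 equiv), 2-ethoxyethanol, CH2Cl2, rt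
Reagents that add atoms: 2-ethoxyethanol, CCOCCO
Why: DDQ abstracts hydride from C4, which is activated by the ortho and para alkoxy groups of the A-ring, and the alcohol adds to the benzylic cation from the face opposite the C3 hydroxyl to give the 3,4-trans ether (oxidative benzylic C–H etherification).

Step 9
Reactants: 17 5,7,3',4'-tetra-O-benzyl-4β-(2-ethoxyethoxy)-(−)-epicatechin; 18 3,4,5-tris(benzyloxy)benzoic acid
Product: 19 5,7,3',4'-tetra-O-benzyl-4β-(2-ethoxyethoxy)-3-O-[3,4,5-tris(benzyloxy)benzoyl]-(−)-epicatechin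
Conditions: DCC, DMAP, CH2Cl2, rt
Reagents that add atoms: none
Why: Steglich esterification acylates the only free hydroxyl under neutral conditions that leave the acid-labile C4 ether in place.

Step 10
Reactants: 19 5,7,3',4'-tetra-O-benzyl-4β-(2-ethoxyethoxy)-3-O-[3,4,5-tris(benzyloxy)benzoyl]-(−)-epicatechin; 14 3,5,7,3',4'-penta-O-benzyl-(+)-catechin
Product: 20 perbenzylated dimer [epicatechin 3-O-gallate]-(4β→8)-[catechin] carrying twelve benzyl ethers
Conditions: 14 (3 equiv, excess recovered), TMSOTf (0.2 equiv), CH2Cl2, −78 → −20 °C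
Reagents that add atoms: none
Why: TMSOTf ionises the C4 ether; the cation is bridged by the carbonyl oxygen of the 3-O-galloyl group, so C8 of 14, the less hindered nucleophilic carbon of its phloroglucinol ring, should attack trans to C3–O and set the new C4 centre as 4β (Friedel–Crafts-type interflavan coupling with neighbouring-group participation).

Step 11
Reactants: 19 5,7,3',4'-tetra-O-benzyl-4β-(2-ethoxyethoxy)-3-O-[3,4,5-tris(benzyloxy)benzoyl]-(−)-epicatechin; 20 perbenzylated dimer
Product: 21 perbenzylated trimer [epicatechin 3-O-gallate]-(4β→8)-[epicatechin 3-O-gallate]-(4β→8)-[catechin] carrying nineteen benzyl ethers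
Conditions: 20 (2 equiv, excess recovered), TMSOTf (0.2 equiv), CH2Cl2, −78 → −20 °C
Reagents that add atoms: none
Why: The same Lewis acid-mediated coupling; C8 of the upper unit of 20 is the most accessible nucleophilic carbon (C8 of the lower unit is occupied and the C6 positions lie between two benzyloxy groups), and acyloxy participation again should give the 3,4-trans (4β) bond.

Step 12
Reactants: 21 perbenzylated trimer
Product: 22 (−)-epicatechin 3-O-gallate-(4β→8)-(−)-epicatechin 3-O-gallate-(4β→8)-(+)-catechin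
Conditions: H2 (1 atm), Pd(OH)2/C, THF/MeOH/H2O, rt
Reagents that add atoms: none
Why: Hydrogenolysis of the nineteen benzyl ethers over Pearlman's catalyst is neutral, so the gallate esters, the interflavan bonds and all eight stereocentres should be untouched.

Compound list
1 | 1,3,5-trifluorobenzene | Fc1cc(F)cc(F)c1 | starting material
2 | 1,3-bis(benzyloxy)-5-fluorobenzene | Fc1cc(OCc2ccccc2)cc(OCc2ccccc2)c1 | intermediate
3 | methyl (2S)-oxirane-2-carboxylate, methyl (S)-glycidate | COC(=O)[C@@H]1CO1 | starting material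
4 | [2,4-bis(benzyloxy)-6-fluorophenyl]lithium | [Li]c1c(F)cc(OCc2ccccc2)cc1OCc1ccccc1 | intermediate
5 | [2,4-bis(benzyloxy)-6-fluorophenyl]magnesium bromide | Br[Mg]c1c(F)cc(OCc2ccccc2)cc1OCc1ccccc1 | intermediate
6 | methyl (2S)-3-[2,4-bis(benzyloxy)-6-fluorophenyl]-2-hydroxypropanoate | COC(=O)[C@@H](O)Cc1c(F)cc(OCc2ccccc2)cc1OCc1ccccc1 | intermediate
7 | methyl (2S)-2-(benzyloxy)-3-[2,4-bis(benzyloxy)-6-fluorophenyl]propanoate | COC(=O)[C@@H](OCc1ccccc1)Cc1c(F)cc(OCc2ccccc2)cc1OCc1ccccc1 | intermediate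
8 | (2S)-2-(benzyloxy)-3-[2,4-bis(benzyloxy)-6-fluorophenyl]propanal | O=C[C@@H](OCc1ccccc1)Cc1c(F)cc(OCc2ccccc2)cc1OCc1ccccc1 | intermediate
9 | 4-bromo-1,2-bis(benzyloxy)benzene | Brc1ccc(OCc2ccccc2)c(OCc2ccccc2)c1 | starting material
10 | [3,4-bis(benzyloxy)phenyl]lithium | [Li]c1ccc(OCc2ccccc2)c(OCc2ccccc2)c1 | intermediate
11 | [3,4-bis(benzyloxy)phenyl]titanium triisopropoxide | CC(C)O[Ti](OC(C)C)(OC(C)C)c1ccc(OCc2ccccc2)c(OCc2ccccc2)c1 | intermediate
12 | (1R,2S)-2-(benzyloxy)-1-[3,4-bis(benzyloxy)phenyl]-3-[2,4-bis(benzyloxy)-6-fluorophenyl]propan-1-ol | O[C@H](c1ccc(OCc2ccccc2)c(OCc2ccccc2)c1)[C@@H](OCc1ccccc1)Cc1c(F)cc(OCc2ccccc2)cc1OCc1ccccc1 | intermediate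
13 | potassium alkoxide of 12 | [K]O[C@H](c1ccc(OCc2ccccc2)c(OCc2ccccc2)c1)[C@@H](OCc1ccccc1)Cc1c(F)cc(OCc2ccccc2)cc1OCc1ccccc1 | intermediate
14 | 3,5,7,3',4'-penta-O-benzyl-(+)-catechin, (2R,3S)-3,5,7-tris(benzyloxy)-2-[3,4-bis(benzyloxy)phenyl]chromane | c1ccccc1CO[C@H]1Cc2c(OCc3ccccc3)cc(OCc3ccccc3)cc2O[C@@H]1c1ccc(OCc2ccccc2)c(OCc2ccccc2)c1 | intermediate
15 | (−)-epicatechin, (2R,3R) | O[C@@H]1Cc2c(O)cc(O)cc2O[C@@H]1c1ccc(O)c(O)c1 | starting material
16 | 5,7,3',4'-tetra-O-benzyl-(−)-epicatechin | O[C@@H]1Cc2c(OCc3ccccc3)cc(OCc3ccccc3)cc2O[C@@H]1c1ccc(OCc2ccccc2)c(OCc2ccccc2)c1 | intermediate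
17 | 5,7,3',4'-tetra-O-benzyl-4β-(2-ethoxyethoxy)-(−)-epicatechin (2,3-cis, 3,4-trans) | CCOCCO[C@H]1c2c(OCc3ccccc3)cc(OCc3ccccc3)cc2O[C@H](c2ccc(OCc3ccccc3)c(OCc3ccccc3)c2)[C@@H]1O | intermediate
18 | 3,4,5-tris(benzyloxy)benzoic acid | OC(=O)c1cc(OCc2ccccc2)c(OCc2ccccc2)c(OCc2ccccc2)c1 | starting material
19 | 5,7,3',4'-tetra-O-benzyl-4β-(2-ethoxyethoxy)-3-O-[3,4,5-tris(benzyloxy)benzoyl]-(−)-epicatechin | CCOCCO[C@H]1c2c(OCc3ccccc3)cc(OCc3ccccc3)cc2O[C@H](c2ccc(OCc3ccccc3)c(OCc3ccccc3)c2)[C@@H]1OC(=O)c1cc(OCc2ccccc2)c(OCc2ccccc2)c(OCc2ccccc2)c1 | intermediate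
20 | perbenzylated dimer: [5,7,3',4'-tetra-O-benzyl-3-O-(tri-O-benzylgalloyl)epicatechin]-(4β→8)-[3,5,7,3',4'-penta-O-benzylcatechin] | O=C(O[C@@H]1[C@@H](c2c(OCc3ccccc3)cc(OCc3ccccc3)c3c2O[C@H](c2ccc(OCc4ccccc4)c(OCc4ccccc4)c2)[C@@H](OCc2ccccc2)C3)c2c(OCc3ccccc3)cc(OCc3ccccc3)cc2O[C@@H]1c1ccc(OCc2ccccc2)c(OCc2ccccc2)c1)c1cc(OCc2ccccc2)c(OCc2ccccc2)c(OCc2ccccc2)c1 | intermediate
21 | perbenzylated trimer: [tetra-O-benzyl-3-O-(tri-O-benzylgalloyl)epicatechin]-(4β→8)-[tetra-O-benzyl-3-O-(tri-O-benzylgalloyl)epicatechin]-(4β→8)-[penta-O-benzylcatechin] | O=C(O[C@@H]1[C@@H](c2c(OCc3ccccc3)cc(OCc3ccccc3)c3c2O[C@H](c2ccc(OCc4ccccc4)c(OCc4ccccc4)c2)[C@@H](OCc2ccccc2)C3)c2c(OCc3ccccc3)cc(OCc3ccccc3)c([C@H]3c4c(OCc5ccccc5)cc(OCc5ccccc5)cc4O[C@H](c4ccc(OCc5ccccc5)c(OCc5ccccc5)c4)[C@@H]3OC(=O)c3cc(OCc4ccccc4)c(OCc4ccccc4)c(OCc4ccccc4)c3)c2O[C@@H]1c1ccc(OCc2ccccc2)c(OCc2ccccc2)c1)c1cc(OCc2ccccc2)c(OCc2ccccc2)c(OCc2ccccc2)c1 | intermediate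
22 | (−)-epicatechin 3-O-gallate-(4β→8)-(−)-epicatechin 3-O-gallate-(4β→8)-(+)-catechin | O=C(O[C@@H]1[C@@H](c2c(O)cc(O)c3c2O[C@H](c2ccc(O)c(O)c2)[C@@H](O)C3)c2c(O)cc(O)c([C@H]3c4c(O)cc(O)cc4O[C@H](c4ccc(O)c(O)c4)[C@@H]3OC(=O)c3cc(O)c(O)c(O)c3)c2O[C@@H]1c1ccc(O)c(O)c1)c1cc(O)c(O)c(O)c1 | target

Total step count: 12
Longest linear sequence: 9 steps (steps 1–6, then 10, 11 and 12)

Steps most likely to fail

Step 2. What may go wrong: metalation at the ring position between the two benzyloxy groups instead of next to fluorine, loss of LiF from the ortho-fluoro organometallic on warming, or attack on the ester instead of the epoxide. Fallback: the ring position is fixed by electrophilic substitution instead of deprotonation. Setting out from 2, NBS in MeCN at 0 °C should brominate para to one benzyloxy group and next to the small fluorine to give 2-bromo-1,5-bis(benzyloxy)-3-fluorobenzene F1. Br/Mg exchange with iPrMgCl·LiCl in THF at −20 °C should then give [2,4-bis(benzyloxy)-6-fluorophenyl]magnesium chloride F2, which opens 3 under the same copper catalysis and comes back to the route at 6.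

Step 5. What may go wrong: poor facial selectivity of the aryl addition, or epimerisation of the α-alkoxy aldehyde before it reacts. Fallback: stereocontrol is moved from C–C to C–H bond formation. Setting out from 8, [3,4-bis(benzyloxy)phenyl]magnesium bromide F3 (from 9 and Mg) is added without regard to selectivity to give (2S)-2-(benzyloxy)-1-[3,4-bis(benzyloxy)phenyl]-3-[2,4-bis(benzyloxy)-6-fluorophenyl]propan-1-ol as a mixture of C1 epimers F4. Dess–Martin oxidation gives (2S)-2-(benzyloxy)-1-[3,4-bis(benzyloxy)phenyl]-3-[2,4-bis(benzyloxy)-6-fluorophenyl]propan-1-one F5. Reduction with Zn(BH4)2 in Et2O at −30 °C delivers hydride within the zinc chelate of the carbonyl and benzyloxy oxygens (Cram chelate), which should give the anti alcohol and come back to the route at 12.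

Step 6. What may go wrong: slow addition of the alkoxide to the electron-rich fluoroarene, with decomposition on prolonged heating with base. Fallback: the mechanism is switched from addition–elimination to elimination–addition. Setting out from 12, LiTMP (2.5 equiv, THF, −78 → 0 °C) should form the lithium alkoxide, lithiate the ring C–H flanked by F and OBn and expel LiF to give the lithium alkoxide of the 7,8-aryne F6. The tethered alkoxide should add to the aryne carbon remote from the benzyloxy group (six-membered ring, carbanion placed next to OBn), and protonation on work-up comes back to the route at 14.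

Further compounds
F1 | step 2 | 2-bromo-1,5-bis(benzyloxy)-3-fluorobenzene | Brc1c(F)cc(OCc2ccccc2)cc1OCc1ccccc1
F2 | step 2 | [2,4-bis(benzyloxy)-6-fluorophenyl]magnesium chloride | Cl[Mg]c1c(F)cc(OCc2ccccc2)cc1OCc1ccccc1
F3 | step 5 | [3,4-bis(benzyloxy)phenyl]magnesium bromide | Br[Mg]c1ccc(OCc2ccccc2)c(OCc2ccccc2)c1
F4 | step 5 | (2S)-2-(benzyloxy)-1-[3,4-bis(benzyloxy)phenyl]-3-[2,4-bis(benzyloxy)-6-fluorophenyl]propan-1-ol, mixture of C1 epimers | OC(c1ccc(OCc2ccccc2)c(OCc2ccccc2)c1)[C@@H](OCc1ccccc1)Cc1c(F)cc(OCc2ccccc2)cc1OCc1ccccc1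
F5 | step 5 | (2S)-2-(benzyloxy)-1-[3,4-bis(benzyloxy)phenyl]-3-[2,4-bis(benzyloxy)-6-fluorophenyl]propan-1-one | O=C(c1ccc(OCc2ccccc2)c(OCc2ccccc2)c1)[C@@H](OCc1ccccc1)Cc1c(F)cc(OCc2ccccc2)cc1OCc1ccccc1
F6 | step 6 | lithium alkoxide of the 7,8-aryne derived from 12 (transient) | [Li]O[C@H](c1ccc(OCc2ccccc2)c(OCc2ccccc2)c1)[C@@H](OCc1ccccc1)CC1=C(OCc2ccccc2)C=C(OCc2ccccc2)C#C1
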